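## Retrosynthetic overview
1. Schweinfurthin I ⇒ its tris-MOM ether, opened by one global acetal cleavage at the end.
2. Stilbene C=C ⇒ two aldehydes. The geranylated 4-alkoxybenzaldehyde is converted in situ into its NH2-hydrazone, so its former carbonyl carbon reacts as a benzyl carbanion. It attacks 3,5-bis(MOMO)benzaldehyde under Ru(II) catalysis; N2 and H2O leave and the E-alkene forms directly.
3. Aryl–geranyl bond ⇒ ortho-C-alkylation of 4-hydroxybenzaldehyde phenoxide with geranyl bromide, whose E-alkene is bought in.
4. No ring is formed: both benzene rings are purchased as hydroxybenzaldehydes.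

Assumption: the target has no stereocentre and is achiral, so "single enantiomer" is read as the single (E,E) geometric isomer drawn.

## Route

Step 1
Reactants: 1 4-hydroxybenzaldehyde; 2 geranyl bromide
Product: 3 3-geranyl-4-hydroxybenzaldehyde
Conditions: 1 (2 equiv), KOH (2 equiv), H2O, 2 (1 equiv), rt, 24 h; hexane wash of the basic phase; then 1 M HCl, 0 °C
Reagents that add atoms: none
Why: Ortho-C-allylation of an ambident phenoxide, in which water hydrogen-bonds the phenoxide oxygen so the soft allylic bromide is taken in SN2 fashion by the ortho carbon (para is blocked by CHO), the E-alkene of 2 is untouched, excess cheap 1 limits dialkylation, and the neutral O-geranyl by-product goes into the hexane wash.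

Step 2
Reactants: 3 3-geranyl-4-hydroxybenzaldehyde
Product: 4 3-geranyl-4-(methoxymethoxy)benzaldehyde
Conditions: NaH (1.2 equiv), MOMCl (1.3 equiv), DMF, 0 °C to rt
Reagents that add atoms: chloromethyl methyl ether (MOMCl), COCCl
Why: Williamson-type O-alkylation of the sodium phenoxide by the hard electrophile MOMCl removes the acidic OH that would quench the catalytic base of step 4, and the non-enolisable aldehyde and both alkenes are inert.

Step 3
Reactants: 5 3,5-dihydroxybenzaldehyde
Product: 6 3,5-bis(methoxymethoxy)benzaldehyde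
Conditions: NaH (2.5 equiv), MOMCl (2.6 equiv), DMF, 0 °C to rt
Reagents that add atoms: chloromethyl methyl ether (MOMCl), COCCl
Why: Double Williamson-type O-alkylation gives a base-, fluoride- and hydrazine-stable bis-acetal whose meta-alkoxy groups keep the aldehyde strongly electrophilic.

Step 4
Reactants: 4 3-geranyl-4-(methoxymethoxy)benzaldehyde (1.2 equiv); 6 3,5-bis(methoxymethoxy)benzaldehyde (1.0 equiv)
Product: 9 (E)-3-geranyl-4,3',5'-tris(methoxymethoxy)stilbene, via aldehyde hydrazone 7 (not isolated), via hydroxy diazene adduct 8 (not isolated)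
Conditions: (i) 4, N2H4·H2O (1.0 equiv to 4), THF, Na2SO4, rt, 1 h; (ii) solution added to 6, [Ru(p-cymene)Cl2]2 (1.5 mol %), dmpe (3 mol %), KOtBu (50 mol %), CsF (75 mol %), THF, 45 °C, 16 h, N2
Reagents that add atoms: hydrazine monohydrate, NN.O (its two N atoms stand only in 7 and 8 and leave as N2 before 9)
Why: Ru(II)-catalysed carbonyl reductive cross-coupling by hydrazone umpolung, in which N-ruthenated 7 makes the former carbonyl carbon of 4 nucleophilic, it adds to the more electrophilic aldehyde 6 through a six-membered transition state to give 8, and KOtBu then drives E1cB-type loss of N2 and hydroxide to the thermodynamically favoured E-stilbene, while the MOM ethers and the trisubstituted geranyl alkenes tolerate the mild basic medium.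

Step 5
Reactants: 9 (E)-3-geranyl-4,3',5'-tris(methoxymethoxy)stilbene
Product: 10 schweinfurthin I
Conditions: p-TsOH·H2O (cat.), MeOH, rt, 20 h, dark; NaHCO3 quench
Reagents that add atoms: none
Why: Acid-catalysed transacetalisation to methanol cleaves all three aryl MOM ethers at room temperature, which is mild enough to leave prenylated and geranylated phenolic stilbenes uncyclised, and exclusion of light keeps the stilbene E.

## Compound list
1 | 4-hydroxybenzaldehyde | O=Cc1ccc(O)cc1 | starting material
2 | geranyl bromide, (2E)-1-bromo-3,7-dimethylocta-2,6-diene | CC(C)=CCC/C(C)=C/CBr | starting material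
3 | 3-geranyl-4-hydroxybenzaldehyde, 3-[(2E)-3,7-dimethylocta-2,6-dien-1-yl]-4-hydroxybenzaldehyde | CC(C)=CCC/C(C)=C/Cc1cc(C=O)ccc1O | intermediate
4 | 3-geranyl-4-(methoxymethoxy)benzaldehyde | CC(C)=CCC/C(C)=C/Cc1cc(C=O)ccc1OCOC | intermediate
5 | 3,5-dihydroxybenzaldehyde | O=Cc1cc(O)cc(O)c1 | starting material
6 | 3,5-bis(methoxymethoxy)benzaldehyde | COCOc1cc(C=O)cc(OCOC)c1 | intermediate
7 | (E)-NH2-hydrazone of 4, [3-geranyl-4-(methoxymethoxy)benzylidene]hydrazine | CC(C)=CCC/C(C)=C/Cc1cc(/C=N/N)ccc1OCOC | intermediate (not isolated)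
8 | hydroxy diazene adduct, 2-diazenyl-2-[3-geranyl-4-(MOMO)phenyl]-1-[3,5-bis(MOMO)phenyl]ethanol (metal-bound; both transient sp3 centres unassigned and lost on elimination) | CC(C)=CCC/C(C)=C/Cc1cc(C(N=N)C(O)c2cc(OCOC)cc(OCOC)c2)ccc1OCOC | intermediate (not isolated)
9 | (E)-3-geranyl-4,3',5'-tris(methoxymethoxy)stilbene | CC(C)=CCC/C(C)=C/Cc1cc(/C=C/c2cc(OCOC)cc(OCOC)c2)ccc1OCOC | intermediate
10 | schweinfurthin I, 5-{(E)-2-[3-geranyl-4-hydroxyphenyl]ethenyl}benzene-1,3-diol | CC(C)=CCC/C(C)=C/Cc1cc(/C=C/c2cc(O)cc(O)c2)ccc1O | target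

## Step count and risks
Total steps: 5. Longest linear sequence: 4 (steps 1, 2, 4, 5).

**Step 4 (highest risk).** The likely failure modes are:
- mixed azine formation;
- protonation of the adduct to the 1,2-diarylethanol instead of elimination;
- partner scrambling by hydrazone exchange;
- an E/Z mixture.

The fallback sets out from 4 and comes back at 9, and it keeps the aldehyde carbon of 4 as the nucleophile. Compound 4 is condensed with TsNHNH2 (MeOH, rt) to the N-tosylhydrazone F1. NaOMe converts this into its sodium salt F2. At 40 °C in toluene with BnEt3NCl, the salt releases the aryldiazomethane F3. ClFe(TPP) (1 mol %) and P(OMe)3 trap the derived carbene as the trimethoxyphosphonium ylide F4. This ylide olefinates 6 in a strongly E-selective Wittig-type step to give 9.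

**Step 1.** O- versus C-alkylation and dialkylation can keep the yield low. The fallback sets out from 1 (with 2) and comes back at 3. The phenol is deliberately O-alkylated (K2CO3, acetone, reflux) to 4-(geranyloxy)benzaldehyde F5. The geranyl group is then moved to the ortho carbon by a Florisil-promoted [1,3] shift (toluene, 110 °C). This shift works on electron-poor aryl allyl ethers and retains the E-alkene.

**Step 5.** Brønsted acid can cyclise the ortho-geranyl phenol to a chroman. The fallback sets out from 9 and comes back at 10, and it avoids protic acid. TMSOTf and 2,2'-bipyridyl (MeCN, 0 °C to rt) exchange each aryl MOM group for silicon, giving the tris(trimethylsilyl) ether F6. Adding water hydrolyses this near neutrality to 10.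

## Further compounds
F1 | step 4 | N-tosylhydrazone of 4 | CC(C)=CCC/C(C)=C/Cc1cc(/C=N/NS(=O)(=O)c2ccc(C)cc2)ccc1OCOC
F2 | step 4 | sodium salt of the N-tosylhydrazone | CC(C)=CCC/C(C)=C/Cc1cc(/C=N/[N-]S(=O)(=O)c2ccc(C)cc2)ccc1OCOC.[Na+]
F3 | step 4 | [3-geranyl-4-(methoxymethoxy)phenyl]diazomethane | CC(C)=CCC/C(C)=C/Cc1cc(C=[N+]=[N-])ccc1OCOC
F4 | step 4 | trimethoxyphosphonium [3-geranyl-4-(methoxymethoxy)benzylide] | CC(C)=CCC/C(C)=C/Cc1cc(C=P(OC)(OC)OC)ccc1OCOC
F5 | step 1 | 4-(geranyloxy)benzaldehyde | CC(C)=CCC/C(C)=C/COc1ccc(C=O)cc1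
F6 | step 5 | tris(trimethylsilyl) ether of schweinfurthin I | CC(C)=CCC/C(C)=C/Cc1cc(/C=C/c2cc(O[Si](C)(C)C)cc(O[Si](C)(C)C)c2)ccc1O[Si](C)(C)C
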